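**Retrosynthetic overview**

- Numbering: C1 is the quaternary carbinol carbon carrying C7H2–OBz, then C2 (OAc), C3 (OBz), C4=C5 and C6 (OAc); the cyclohexene is the only ring.
- Feature: C2 and C3 are adjacent secondary carbinol carbons between C1 and the C4=C5 bond. This is the oxidised ortho/meta edge of a monosubstituted benzene whose substituted carbon becomes C1, so C2–O and C3–O come from enzymatic cis-dihydroxylation of bromobenzene.
- The trans C6–OAc/C1–OH pair comes from anti acetolysis at allylic C6 of a C1–C6 oxirane. The oxirane, cis to C2–O, comes from C2–OH-directed epoxidation of C1=C6. The C3–OBz, trans to C2–O, comes from Mitsunobu inversion of the cis-diol.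
- C1–C7 comes from Stille hydroxymethylation of the C1–Br bond on the acetonide-protected diene.
- Ring order: no carbocycle is built, because the benzene ring becomes the cyclohexene. Only a temporary dioxolane (formed in step 2, removed in step 5) and the oxirane (formed in step 6, opened in step 9) are made.

Key step: step 1

Remark: in step 1 the reducing equivalents come from the glucose metabolism of the host cells, which recycle the nicotinamide cofactor.
Remark: the CIP descriptor of C1 changes between 10, 11 and 13 only because substituent priorities change; the C1–O bond is never broken.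

**Step 1**
Reactants: 1 bromobenzene
Product: 2 (1S,2S)-3-bromocyclohexa-3,5-diene-1,2-diol
Conditions: Escherichia coli JM109(pDTG601) whole cells (toluene dioxygenase, IPTG-induced), D-glucose feed, air, mineral salts medium pH 7.0, 35 °C; EtOAc extraction
Reagents that add atoms: dioxygen, O=O
Why: Toluene dioxygenase, a Rieske non-heme iron dioxygenase, binds the arene beside its mononuclear iron centre, activates O2 with two electrons relayed from the reduced nicotinamide cofactor, and transfers both oxygen atoms suprafacially to C2 and C3, so the two C–O bonds form cis and the C1(Br)=C6/C4=C5 diene remains. The closest known reaction type is the established whole-cell cis-dihydroxylation of monohalobenzenes by recombinant strains carrying the tod genes, of which this is a direct case. No ring is closed; the carbocycle is the dearomatised arene ring. Both new stereocentres (C2 and C3, each S in the diol, both hydroxyls on one face) are set by the enzyme pocket, which holds the bromine so that only the adjacent ortho/meta edge faces the iron-bound oxygen, from one side. The step needs regioselectivity for the 2,3-edge over the 3,4-edge and the ipso position, enantiofacial selectivity, and survival of the diene diol; the first two are secured by the single bromine substituent, which the pocket reads much as it reads the methyl group of toluene, and the third by a host that lacks the diol dehydrogenase and by neutral extraction.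

**Step 2**
Reactants: 2 (1S,2S)-3-bromocyclohexa-3,5-diene-1,2-diol
Product: 3 (3aS,7aS)-4-bromo-2,2-dimethyl-3a,7a-dihydro-1,3-benzodioxole (cis-fused acetonide)
Conditions: 2,2-dimethoxypropane, p-TsOH·H2O (cat.), acetone, 0 °C to rt; Et3N quench; stored cold and used soon
Reagents that add atoms: 2,2-dimethoxypropane, COC(C)(C)OC
Why: Acid-catalysed transketalisation of the cis-1,2-diol should give the cis-fused dioxolane quickly, without touching a stereocentre, and it masks the diol against dehydration during the coupling.

**Step 3**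
Reactants: 3 (3aS,7aS)-4-bromo-2,2-dimethyl-3a,7a-dihydro-1,3-benzodioxole; 4 (tributylstannyl)methanol
Product: 5 [(3aR,7aS)-2,2-dimethyl-3a,7a-dihydro-1,3-benzodioxol-4-yl]methanol
Conditions: Pd(PPh3)4 (5 mol %), 1,4-dioxane (0.05 M), BHT (trace), 80 °C, Ar
Reagents that add atoms: (tributylstannyl)methanol, OC[Sn](CCCC)(CCCC)CCCC
Why: Stille coupling: oxidative addition of the C1–Br bond to zerovalent palladium, transfer of the α-oxygenated hydroxymethyl group from tin in preference to butyl, and reductive elimination should form C1–C7; high dilution limits Diels–Alder dimerisation of the diene.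

**Step 4**
Reactants: 5 [(3aR,7aS)-2,2-dimethyl-3a,7a-dihydro-1,3-benzodioxol-4-yl]methanol
Product: 6 [(3aR,7aS)-2,2-dimethyl-3a,7a-dihydro-1,3-benzodioxol-4-yl]methyl benzoate
Conditions: BzCl, Et3N, DMAP (cat.), CH2Cl2, 0 °C
Reagents that add atoms: benzoyl chloride, O=C(Cl)c1ccccc1
Why: DMAP-catalysed acylation of the only free hydroxyl, the primary allylic C7–OH, should install the C7 benzoate of the target.

**Step 5**
Reactants: 6 [(3aR,7aS)-2,2-dimethyl-3a,7a-dihydro-1,3-benzodioxol-4-yl]methyl benzoate
Product: 7 [(5S,6R)-5,6-dihydroxycyclohexa-1,3-dien-1-yl]methyl benzoate (cis-diol, C2–OH and C3–OH on the same face)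
Conditions: TFA/H2O/THF (1:1:8), 0 °C, short contact; cold aq. NaHCO3 quench; used at once
Reagents that add atoms: none
Why: Acid-catalysed hydrolysis of the isopropylidene ketal is expected to be much faster at 0 °C than acid-catalysed dehydration of the liberated cis-diene diol, and the benzoate is inert to these conditions.

**Step 6**
Reactants: 7 [(5S,6R)-5,6-dihydroxycyclohexa-1,3-dien-1-yl]methyl benzoate
Product: 8 [(1S,2S,3S,6R)-2,3-dihydroxy-7-oxabicyclo[4.1.0]hept-4-en-1-yl]methyl benzoate (oxirane on C1–C6, cis to both hydroxyls)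
Conditions: VO(acac)2 (5 mol %), t-BuOOH (1.1 equiv, in decane), CH2Cl2, 0 °C
Reagents that add atoms: tert-butyl hydroperoxide, CC(C)(C)OO
Why: Hydroxyl-directed epoxidation: the C2–OH, held pseudoaxial by allylic strain with the C1 substituent, binds the vanadium peroxide and should deliver oxygen to the adjacent trisubstituted C1=C6 bond on its own face, which sets C1 and C6 with the oxirane cis to C2–OH; the pseudoequatorial C3–OH is poorly placed to direct attack on C4=C5.

**Step 7**
Reactants: 8 [(1S,2S,3S,6R)-2,3-dihydroxy-7-oxabicyclo[4.1.0]hept-4-en-1-yl]methyl benzoate; 9 benzoic acid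
Product: 10 [(1S,2S,3R,6R)-3-(benzoyloxy)-2-hydroxy-7-oxabicyclo[4.1.0]hept-4-en-1-yl]methyl benzoate (C3–OBz trans to C2–OH)
Conditions: PPh3, DIAD, THF, 0 °C
Reagents that add atoms: benzoic acid, OC(=O)c1ccccc1
Why: Mitsunobu reaction: the allylic, less hindered C3–OH is activated by the PPh3/DIAD adduct and displaced by benzoate in an SN2 step with inversion, which sets C3; the C2–OH, flanked by the fully substituted C1, should not be displaced.

**Step 8**
Reactants: 10 [(1S,2S,3R,6R)-3-(benzoyloxy)-2-hydroxy-7-oxabicyclo[4.1.0]hept-4-en-1-yl]methyl benzoate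
Product: 11 [(1R,2S,3R,6R)-2-acetoxy-3-(benzoyloxy)-7-oxabicyclo[4.1.0]hept-4-en-1-yl]methyl benzoate
Conditions: Ac2O, pyridine, DMAP (cat.), CH2Cl2, 0 °C to rt
Reagents that add atoms: acetic anhydride, CC(=O)OC(C)=O
Why: DMAP-catalysed acetylation of the secondary C2–OH caps the last free hydroxyl before the oxirane is opened, which removes any path for benzoyl migration from C3; the oxirane and esters are inert.

**Step 9**
Reactants: 11 [(1R,2S,3R,6R)-2-acetoxy-3-(benzoyloxy)-7-oxabicyclo[4.1.0]hept-4-en-1-yl]methyl benzoate; 12 acetic acid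
Product: 13 (1R,2S,3R,6S)-2,6-diacetoxy-3-(benzoyloxy)-1-[(benzoyloxy)methyl]cyclohex-4-en-1-ol (target CNP0221209.1)
Conditions: AcOH (solvent), NaOAc (2 equiv), 50 °C
Reagents that add atoms: acetic acid, CC(=O)O
Why: Acetolysis of a vinyl epoxide: the hydrogen-bonded oxirane should be opened by acetate at the allylic C6 in an SN2 step anti to the C6–O bond, which inverts C6 and leaves the C1–O bond on its original face (1,6-trans hydroxy acetate); C1 is fully substituted with electron-withdrawing neighbours and the cis C2–OAc cannot participate at C1.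

**Compound list**

1 | bromobenzene | Brc1ccccc1 | starting material
2 | (1S,2S)-3-bromocyclohexa-3,5-diene-1,2-diol | BrC1=CC=C[C@H](O)[C@@H]1O | intermediate
3 | (3aS,7aS)-4-bromo-2,2-dimethyl-3a,7a-dihydro-1,3-benzodioxole | BrC1=CC=C[C@@H]2OC(C)(C)O[C@H]12 | intermediate
4 | (tributylstannyl)methanol | OC[Sn](CCCC)(CCCC)CCCC | starting material
5 | [(3aR,7aS)-2,2-dimethyl-3a,7a-dihydro-1,3-benzodioxol-4-yl]methanol | OCC1=CC=C[C@@H]2OC(C)(C)O[C@H]12 | intermediate
6 | [(3aR,7aS)-2,2-dimethyl-3a,7a-dihydro-1,3-benzodioxol-4-yl]methyl benzoate | O=C(OCC1=CC=C[C@@H]2OC(C)(C)O[C@H]12)c1ccccc1 | intermediate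
7 | [(5S,6R)-5,6-dihydroxycyclohexa-1,3-dien-1-yl]methyl benzoate | O=C(OCC1=CC=C[C@H](O)[C@@H]1O)c1ccccc1 | intermediate
8 | [(1S,2S,3S,6R)-2,3-dihydroxy-7-oxabicyclo[4.1.0]hept-4-en-1-yl]methyl benzoate | O1[C@@H]2C=C[C@H](O)[C@H](O)[C@]12COC(=O)c1ccccc1 | intermediate
9 | benzoic acid | OC(=O)c1ccccc1 | starting material
10 | [(1S,2S,3R,6R)-3-(benzoyloxy)-2-hydroxy-7-oxabicyclo[4.1.0]hept-4-en-1-yl]methyl benzoate | O1[C@@H]2C=C[C@@H](OC(=O)c3ccccc3)[C@H](O)[C@]12COC(=O)c1ccccc1 | intermediate
11 | [(1R,2S,3R,6R)-2-acetoxy-3-(benzoyloxy)-7-oxabicyclo[4.1.0]hept-4-en-1-yl]methyl benzoate | O1[C@@H]2C=C[C@@H](OC(=O)c3ccccc3)[C@H](OC(C)=O)[C@]12COC(=O)c1ccccc1 | intermediate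
12 | acetic acid | CC(=O)O | starting material
13 | (1R,2S,3R,6S)-2,6-diacetoxy-3-(benzoyloxy)-1-[(benzoyloxy)methyl]cyclohex-4-en-1-ol | CC(=O)O[C@H]1C=C[C@@H](OC(=O)c2ccccc2)[C@H](OC(C)=O)[C@@]1(O)COC(=O)c1ccccc1 | target

**Step count and risks**

Total step count: 9. Longest linear sequence: 9 steps (1 to 13).

Steps most likely to fail:

1. Step 5. Acid-catalysed loss of water from the liberated cyclohexadiene diol, with rearomatisation to a phenol, may compete with ketal hydrolysis. The fallback avoids acid altogether and runs from compound 2 back to compound 7. Diol 2 would be silylated (Et3SiCl, imidazole, DMF, 0 °C) to the bis(triethylsilyl) ether of 2, F1. Stille coupling of F1 with 4 under the conditions of step 3 would give the bis(triethylsilyl) ether of the hydroxymethyl diene diol, F2. Benzoylation as in step 4 would give its benzoate, F3. Desilylation with Bu4NF buffered with AcOH in THF at 0 °C, under near-neutral conditions, would then release diol 7.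

2. Step 6. Oxygen transfer may go partly to the C4=C5 bond under direction of C3–OH; a second epoxidation or oxidation of the dienol may also occur. The fallback changes the directing arrangement and runs from compound 5 back to compound 8. The acetonide of 5 would be hydrolysed as in step 5 to (1S,2R)-3-(hydroxymethyl)cyclohexa-3,5-diene-1,2-diol, F4. In F4 the C1=C6 bond carries two allylic hydroxyls (C7–OH and C2–OH) and no deactivating ester, so VO(acac)2/t-BuOOH should epoxidise it alone and on the face of C2–OH, giving (1S,2S,3S,6R)-1-(hydroxymethyl)-7-oxabicyclo[4.1.0]hept-4-ene-2,3-diol, F5. Selective benzoylation of the primary C7–OH (BzCl 1.0 equiv, 2,4,6-collidine, CH2Cl2, −40 °C) would give 8.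

3. Step 9. Regiocontrol in the opening of the vinyl epoxide may be lost through conjugate (1,4) addition of acetate at C4, or through participation of the C7 or C3 benzoate, leading to acyl shift or attack at C1. The fallback uses the free C2–OH as a tether and runs from compound 10 back to compound 13. Treating epoxy alcohol 10 with Ti(OiPr)4 and AcOH in CH2Cl2 at rt should bind titanium to the C2 alkoxide and the cis oxirane oxygen and deliver acetate to the distal allylic C6 with inversion, giving (1S,2S,3R,6S)-6-acetoxy-3-(benzoyloxy)-1-[(benzoyloxy)methyl]cyclohex-4-ene-1,2-diol, F6. Acetylation with Ac2O/pyridine at 0 °C should then esterify only the secondary C2–OH, not the tertiary C1–OH, and give 13.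

**Further compounds**

F1 | step 5 | bis(triethylsilyl) ether of (1S,2S)-3-bromocyclohexa-3,5-diene-1,2-diol | BrC1=CC=C[C@H](O[Si](CC)(CC)CC)[C@@H]1O[Si](CC)(CC)CC
F2 | step 5 | bis(triethylsilyl) ether of (1S,2R)-3-(hydroxymethyl)cyclohexa-3,5-diene-1,2-diol (C7–OH free) | OCC1=CC=C[C@H](O[Si](CC)(CC)CC)[C@@H]1O[Si](CC)(CC)CC
F3 | step 5 | [(5S,6R)-5,6-bis(triethylsilyloxy)cyclohexa-1,3-dien-1-yl]methyl benzoate | O=C(OCC1=CC=C[C@H](O[Si](CC)(CC)CC)[C@@H]1O[Si](CC)(CC)CC)c1ccccc1
F4 | step 6 | (1S,2R)-3-(hydroxymethyl)cyclohexa-3,5-diene-1,2-diol | OCC1=CC=C[C@H](O)[C@@H]1O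
F5 | step 6 | (1S,2S,3S,6R)-1-(hydroxymethyl)-7-oxabicyclo[4.1.0]hept-4-ene-2,3-diol | O1[C@@H]2C=C[C@H](O)[C@H](O)[C@]12CO
F6 | step 9 | (1S,2S,3R,6S)-6-acetoxy-3-(benzoyloxy)-1-[(benzoyloxy)methyl]cyclohex-4-ene-1,2-diol | CC(=O)O[C@H]1C=C[C@@H](OC(=O)c2ccccc2)[C@H](O)[C@@]1(O)COC(=O)c1ccccc1
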